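(Readings and results are simulated with made-up constants; noise was put on by code.)

The constants come first, so the examiner starts there, with the flasks, the earlier readings and the questions on the table.

| setting | zeta | alpha | theta | summer | dusk | noon | winter |
|---|---|---|---|---|---|---|---|
| D | 0.050 M | 0.050 M | 0.087 M | 0.050 M | 0.050 M | 0.050 M | 0.10 M |
| X | 0.24 equiv | 1 equiv | 0.90 equiv | 0.900 equiv | 0.900 equiv | 1.40 equiv | 0.450 equiv |
| G | 1 equiv | 1 equiv | 1 equiv | 3.00 equiv | 1.00 equiv | 0.330 equiv | 1.00 equiv |
| temperature | −5 °C | 17 °C | −5 °C | 5 °C | 25 °C | 10 °C | −15 °C |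
| remark | run made earlier | run made earlier | run made earlier |  |  |  |  |
| time |  |  |  | 4.0 min | 4.0 min | 4.0 min | 4.0 min |

| run | time / min | E / % |
|---|---|---|
| zeta | 3.00 | 1.2 |
| zeta | 6.00 | 2.2 |
| zeta | 8.00 | 2.4 |
| zeta | 12.0 | 2.2 |
| zeta | 20.0 | 2.9 |
| alpha | 0.250 | 2.5 |
| alpha | 0.833 | 7.0 |
| alpha | 1.33 | 9.7 |
| alpha | 2.00 | 12.3 |
| alpha | 3.00 | 15.1 |
| alpha | 4.00 | 16.8 |
| theta | 1.33 | 3.7 |
| theta | 4.00 | 8.0 |
| theta | 8.00 | 10.8 |
| theta | 12.0 | 13.2 |
| theta | 20.0 | 14.3 |

(scatter of a reading: 0.3 percentage points)

- ranking by amount of E, in percent of the D charged, from high to low, at 4.0 min (summer / dusk / noon / winter)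
- the same order at 50 s (summer / dusk / noon / winter)
- the amount of E, in percent of the D charged of the flask you put first, at 4.0 min
- the amount of E, in percent of the D charged of the flask you put last, at 4.0 min

*What rate constant do the runs give for E?* Dividing a run's first reading, a share of the D charged, by its time and by [X] as charged gives 0.355 /M/min from theta at −5 °C and 2.00 /M/min from alpha at 17 °C, both as readings.

*Is it really first order in X?* The theta constant, applied to the smaller [X] of zeta, gives 1.28% at zeta's first reading, which stands at 1.2%, so I take the rate of E as k[X][D], first order in an [X] that falls as X is spent.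

*Then why does zeta stop?* It levels near 2.9% of D from 0.24 equiv of X, so I take X as spent there, and 12.1% is the share of spent X that lands in E.

*Spent on what? X could simply die.* In that case the share would grow with concentration and theta would need 21.0%, yet its last reading gives 15.9%, less. I therefore wager on G as a rival for X, and it stays a wager, for zeta, alpha and theta alike were charged with 1 equiv of G. The share is then S[D]/(S[D]+[G]), with the selectivity factor S = 0.137 at −5 °C. Alpha, with 16.8% of E from 1 equiv of X, read in the same way as if its X were spent, gives a rough estimate of S at 17 °C of 0.202.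

*Your order, then?* At 50 s I rank by k[X] as charged: dusk, summer and winter hold 0.0450 M, 0.0450 M and 0.0450 M of X, so I order these by temperature, 25 °C, 5 °C and −15 °C. Noon, at 10 °C with 0.0700 M of X, goes above summer, and I judge the climb of the constant from 0.355 /M/min to 2.00 /M/min between −5 °C and 17 °C enough to keep dusk ahead of noon. At 4.0 min I put noon first, since its 0.330 equiv of G can claim about a quarter of its 1.40 equiv of X. Dusk follows at about 15.1%, then summer, whose 3.00 equiv of G cuts the share to about 5.68% of D, less, and last winter, whose X is worth about 5.44% of D at zeta's share, less again.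

The forecast differs from this: it gives summer > dusk > noon > winter with 27% and 2.7%, and dusk > summer > noon > winter at 50 s, on the ground that “I take G as the kinetically active partner”.

The flasks give noon > dusk > summer > winter, with 25.4% and 2.40%, and dusk > noon > summer > winter at 50 s.

    D + X → E (k = 0.0690 /M/s, Ea = 49.0 kJ/mol)
    G + X → Z (k = 0.330 /M/s, Ea = 38.0 kJ/mol)
    2 D → J (k = 0.0190 /M/s, Ea = 63.0 kJ/mol)
    (constants at 25 °C)

In winter, where D and G are charged equally, 48% of X is left at 4.0 min, and the share 12.1% read from zeta, applied to the X spent, gives 2.80% of D against the 2.40% found. The neighbouring flask is winter with 1.80 equiv of X, and its D and G are also charged equally. It keeps 59% of its X at 4.0 min, so the same share on the X spent gives 8.81% of D, against the 9.87% of E that this neighbour holds.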